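## Structural features

The target is an achiral, linear pentamer of phloroglucinol: five benzene rings A–E joined by four diaryl ether oxygens (A-1–O–B-1, B-6–O–C-1, C-4–O–D-1, D-6–O–E-1; ring positions are written ring letter–number) and carrying eleven free phenolic hydroxyls. Ring A is a 3,5-dihydroxyphenyl group, rings B and D are 1,2,3,5-tetraoxygenated with their two ether bonds on adjacent carbons, ring C has its two ether bonds para to each other, and ring E is a terminal 2,4,6-trihydroxyphenyl ether, that is a 2-aryloxyphloroglucinol. There is no stereocentre, so no stereocentres adjoin and no configuration has to be set; the only stereochemical element in the route is the geometry of a transient enoate. Each ether oxygen joins a carbon flanked by two oxygen-bearing carbons (B-1, C-1, D-1, E-1) to a less crowded carbon (A-1, B-6, C-4, D-6), so every diaryl ether bond is congested on one side; this, and telling eleven similar oxygens apart, is the real difficulty. The rings are very electron-rich: the free polyphenol is prone to air oxidation, the ring CH positions react with electrophiles (halogenating agents, diazonium ions, formaldehyde equivalents) and phloroglucinol ethers can exchange under strong acid, so the hydroxyls stay masked to the end. The key step exploits ring E: its E-2/E-4/E-6 oxygen pattern is that of a folded triketide and E-1, with its ether oxygen to D-6, maps onto the oxygenated chain carbon 6 of a 6-aryloxy-3,5-dioxohexanoate, which is stored as the 4-methoxy-2-pyrone 10 and closed by forming the E-1–E-2 bond.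

## Logic of the disconnections

27 ⇒ 26 ⇒ 25. The eleven O–alkyl bonds are cut last: the O–CH3 bond at E-4 (27 from 26) and the ten O–CH2Ph bonds (26 from 25). The free polyphenol is the most fragile compound, so every hydroxyl travels as an ether; benzyl is used because hydrogenolysis is neutral, and the one methyl ether is the price of building ring E from a 4-methoxypyrone. The gain is that all coupling chemistry runs on robust ethers. The demand is that hydrogenolysis and demethylation spare the four diaryl ether bonds.

25 ⇒ 14 + 24. The C-4–O bond between rings C and D is cut, the oxygen staying on D-1. This splits the pentamer into a three-ring bromide and a two-ring phenol of similar size and uses the oxygen that ring D has carried from the start. The demand is an Ullmann coupling of a phenol with two ortho substituents and an aryl bromide with none.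

14 ⇒ 13 ⇒ 12. Only protecting groups change: the D-1 phenol returns to its methoxymethyl ether and the benzyl groups on E-2 and E-6 are removed. D-1 must be masked while ring E is built and be the only free hydroxyl at the coupling. The demand is an acetal cleavage that leaves four benzyl ethers intact.

12 ⇒ 10 (key). The E-1–E-2 bond is cut; ring E opens to 11 and is stored as the pyrone ring of 10. The congested D-6–O–E-1 diaryl ether becomes an aryl alkyl ether at a CH2 group, and the pyrone supplies all three oxygens of ring E. The demand is that a carbanion stabilised by one ketone and bearing an aryloxy group acylates the ester.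

10 ⇒ 7 + 9, and 9 ⇒ 8. The O–CH2 bond is cut (SN2), then the C–Br bond of 9. This leads to a purchasable pyrone and a monocyclic phenol. The demand is monobromination at the methyl group and a phenol in which only the D-6 oxygen is free.

7 ⇒ 6 ⇒ 5 ⇒ 3 ⇒ 2 ⇒ 1. The D-1 oxygen is traced to the formyl carbon of 3 (C–O from C–C, Baeyer–Villiger through 4), and the protecting groups are removed in turn. In 1 the formyl group tells the oxygens apart, since chelation reserves one ortho hydroxyl for the allyl group. Compound 5, with only the flanked oxygen free, serves both ring D (D-1) and ring B (B-1). The demand is aldehyde oxidation beside an allyl ether and allyl removal beside benzyl and methoxymethyl.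

24 ⇒ 18 + 23. The C-1–O bond between rings B and C is cut, the oxygen staying on B-6. Compound 23 holds iodine on crowded C-1 for this coupling and bromine on C-4 for the last one. The demand is that the coupling takes the C–I bond and leaves C–Br.

18 ⇒ 17 ⇒ 5 + 16, and 16 ⇒ 15. After the allyl group is returned to B-6, the A-1–O bond is cut with the oxygen on B-1. This is the same coupling type as the final one, rehearsed on small compounds. The demand is that the allyl ether survives the coupling.

23 ⇒ 22 ⇒ 21 ⇒ 20 ⇒ 19. Iodine is traced to a diazonium group, then to amino and nitro; the two benzyloxy groups are cut as C–O bonds made by SNAr of fluorides ortho to nitro. The gain is a purchasable arene in which bromine already sits para to nitro. The demand is that alkoxide attacks the fluorides only and that nitro reduction keeps bromine and benzyl.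

## Other disconnections considered

Alternative 1: The cut runs through ring B: two ring C–C bonds (C2–C3 and C5–C6 in the numbering of A1's name) are disconnected, giving diethyl 2-[3,5-bis(benzyloxy)phenoxy]propanedioate A2 and diethyl 3-oxopentanedioate A3. In the forward step NaOEt in hot ethanol lets the two methylene carbons of A3 acylate the two ester groups of A2, and enolisation aromatises ring B as diethyl 5-[3,5-bis(benzyloxy)phenoxy]-2,4,6-trihydroxybenzene-1,3-dicarboxylate A1.
- In its favour: both attacking carbons are doubly activated β-keto ester methylenes. On carbanion activation this alternative is the better of the two, since the chosen key step relies on a carbanion with one carbonyl only.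
- Equal: like the chosen plan it places an ether oxygen on a flanked carbon (B-1) before the ring exists.
- Against it here: the methine of A2 is the most acidic proton present, and once deprotonated A2 is an enolate and a poor acyl donor, so the substrate does not secure the roles of the partners. A1 then needs double ester hydrolysis and decarboxylation. Its two hydroxyls flanking B-1 are equivalent, whereas ring B needs one arylated by ring C and the other protected, a statistical desymmetrisation.
- Comparison: in the chosen plan the same symmetry is an asset, because both hydroxyls flanking E-1 end up alike. On step economy after the ring closure the chosen plan should be ahead.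

Alternative 2: The cut removes four C–O bonds (the hydroxyls at A-5, B-4, D-4 and E-4) and returns them as C–H bonds in the tetradeoxy heptamethyl pentamer A5. In the forward step [Ir(OMe)(cod)]2, 4,4'-di-tert-butyl-2,2'-bipyridine and B2pin2 borylate the four C–H bonds that have no ortho substituent, and NaBO3 oxidises the C–B bonds in the same flask to give the heptamethyl ether A4; no ring closes.
- In its favour: the site selectivity follows the well-established steric rule of this borylation, so on precedent the alternative is the better. The building blocks are simpler (guaiacol- and pyrogallol-type ethers), so the front end should be equal or shorter in steps.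
- Against it here: four borylations must all go to completion on one molecule, and positions with one ortho substituent may leak. A5 still contains all four congested diaryl ether bonds, so the real difficulty is untouched. Seven methyl ethers must then be cleaved by Lewis acid on an eleven-fold phenol, a harsher end than one methyl ether after neutral hydrogenolysis.
- Comparison: the chosen plan spends more steps on oxygenated building blocks but removes one congested ether bond from the coupling problem and ends more gently.

Alternative 3: The cut takes two C–C bonds of ring A, leading to 3-ethoxycyclobut-2-en-1-one A7 and the aryl ethynyl ether A8. In the forward step (Danheiser benzannulation) heating in toluene opens A7 to a vinylketene, which adds to the ynol ether by [2+2] cycloaddition. A 4π ring opening, a 6π closure and tautomerisation then give 3-[2,4-bis(benzyloxy)-6-(methoxymethoxy)phenoxy]-5-ethoxyphenol A6.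
- In its favour: it is an established reaction type with regiochemistry fixed by the polarity of the ynol ether, so on precedent it is the better. Like the chosen key step it makes a congested ether (A-1–O–B-1) without a coupling at a flanked carbon, so on that idea the two are equal.
- Against it here: ring A is the one ring that is purchasable as a bromide and attachable in a single Ullmann step (step 12). A8 would need several steps from a hindered, electron-rich phenol through a dichlorovinyl ether and strong base, which benzyl ethers tolerate poorly, and would be labile.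
- Comparison: the ethyl ether left on ring A needs Lewis-acid cleavage, no better than the methyl ether of the chosen plan. Ring E and the inner rings are not helped, so in step economy the chosen plan should be clearly ahead.

Key step: step 8

Remark on the chemistry: in the ring-opened enoate the ester group and the methylene at chain carbon 4 stay cis on the C2=C3 bond, as they were in the pyrone. Because methoxy outranks that methylene, this geometry is (2E) and not (2Z), and intermediate 11 is named and drawn accordingly. The protecting groups of the precursor are kept. 5-Bromobenzene-1,3-diol and 5-bromo-1,3-difluoro-2-nitrobenzene are taken as purchasable.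

## Route

Step 1
Reactants: 1 2,4,6-trihydroxybenzaldehyde
Product: 2 2,4-bis(benzyloxy)-6-hydroxybenzaldehyde
Conditions: BnBr (2.1 equiv), K2CO3, DMF, 0 °C to rt
Reagents that add atoms: benzyl bromide, BrCc1ccccc1
Why: Williamson etherification; the hydroxyl hydrogen-bonded to the formyl group is the least nucleophilic, so the 4-hydroxyl and one ortho hydroxyl should react and the chelated one remain.

Step 2
Reactants: 2 2,4-bis(benzyloxy)-6-hydroxybenzaldehyde
Product: 3 2-(allyloxy)-4,6-bis(benzyloxy)benzaldehyde
Conditions: allyl bromide, K2CO3, DMF, 60 °C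
Reagents that add atoms: allyl bromide, C=CCBr
Why: Williamson etherification under more forcing conditions overcomes the chelation; allyl is the temporary group orthogonal to benzyl and MOM.

Step 3
Reactants: 3 2-(allyloxy)-4,6-bis(benzyloxy)benzaldehyde
Product: 5 2-(allyloxy)-4,6-bis(benzyloxy)phenol, via aryl formate 4 (not isolated)
Conditions: mCPBA (1.2 equiv), CH2Cl2, 0 °C to rt; then K2CO3 (cat.), MeOH, 0 °C
Reagents that add atoms: mCPBA, O=C(OO)c1cccc(Cl)c1
Why: Baeyer–Villiger (Dakin-type) oxidation: the aryl group, made electron-rich by three ortho/para alkoxy groups, migrates far faster than the electron-poor monosubstituted allyl alkene is epoxidised. Mild methanolysis of formate 4 then frees the flanked phenol, the branch point for rings B and D.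

Step 4
Reactants: 5 2-(allyloxy)-4,6-bis(benzyloxy)phenol
Product: 6 1-(allyloxy)-3,5-bis(benzyloxy)-2-(methoxymethoxy)benzene
Conditions: MOMCl, i-Pr2NEt, CH2Cl2, 0 to 40 °C
Reagents that add atoms: chloromethyl methyl ether, COCCl
Why: Acetal (MOM ether) formation at the only free hydroxyl; it masks the future D-1 oxygen through the basic steps and can later be removed without touching benzyl ethers.

Step 5
Reactants: 6 1-(allyloxy)-3,5-bis(benzyloxy)-2-(methoxymethoxy)benzene
Product: 7 3,5-bis(benzyloxy)-2-(methoxymethoxy)phenol
Conditions: Pd(PPh3)4 (cat.), morpholine, THF, rt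
Reagents that add atoms: none
Why: Tsuji–Trost-type deallylation: zerovalent palladium ionises the allyl aryl ether to a π-allyl complex that morpholine captures; benzyl and MOM ethers are inert.

Step 6
Reactants: 8 4-methoxy-6-methyl-2H-pyran-2-one
Product: 9 6-(bromomethyl)-4-methoxy-2H-pyran-2-one
Conditions: NBS (1.0 equiv), AIBN (cat.), PhCF3, 85 °C
Reagents that add atoms: N-bromosuccinimide, O=C1CCC(=O)N1Br
Why: Wohl–Ziegler bromination: hydrogen abstraction occurs at the methyl group because the radical is delocalised over the pyrone diene; one equivalent of NBS limits dibromination.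

Step 7
Reactants: 7 3,5-bis(benzyloxy)-2-(methoxymethoxy)phenol; 9 6-(bromomethyl)-4-methoxy-2H-pyran-2-one
Product: 10 6-{[3,5-bis(benzyloxy)-2-(methoxymethoxy)phenoxy]methyl}-4-methoxy-2H-pyran-2-one
Conditions: K2CO3, acetone, 50 °C
Reagents that add atoms: none
Why: Williamson SN2 etherification of a primary, allylic-type bromide by the phenoxide of 7; this places the future D-6–O–E-1 oxygen on carbon before ring E exists.

Step 8
Reactants: 10 6-{[3,5-bis(benzyloxy)-2-(methoxymethoxy)phenoxy]methyl}-4-methoxy-2H-pyran-2-one
Product: 12 2-[3,5-bis(benzyloxy)-2-(methoxymethoxy)phenoxy]-5-methoxybenzene-1,3-diol, via keto enoate 11 (not isolated)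
Conditions: Mg(OMe)2 (5 equiv), MeOH–THF, 65 °C; then aq. NH4Cl, 0 °C
Reagents that add atoms: none
Why: Proposed new method: methoxide from Mg(OMe)2 adds to the lactone carbonyl of 10 and opens it to keto enoate 11, in which the ester group and the methylene at chain carbon 4 remain cis on the C2=C3 bond [(2E)], so that chain carbons 1 and 6 are within reach and magnesium chelation keeps the chain folded. Deprotonation at chain carbon 6, which is alpha to the ketone and inductively acidified by the aryloxy oxygen, gives an enolate that attacks the ester carbonyl in a 6-(enolendo)-exo-trig Claisen (Dieckmann-type) closure and forms the E-1–E-2 bond. Loss of methoxide and enolisation then give the aromatic ring as its magnesium phenoxide, a thermodynamic sink that pulls the reversible steps forward. The closest known reaction type is the Mg(OMe)2-induced opening and Claisen recyclisation of 6-(2-oxoalkyl)-4-hydroxy-2-pyrones to acylphloroglucinols, together with the Claisen cyclisation of 3,5-dioxohexanoates to phloroglucinol; the new element is a carbanion activated by a single carbonyl group and carrying an aryloxy substituent. No stereocentre is formed. The step needs C-acylation to win over relactonisation through the enolate oxygen and over exchange of the 4-methoxy group: relactonisation is reversible, exchange is degenerate because methoxide is the only alkoxide present, an aldol closure is impossible because chain carbon 2 is vinylic, and only the Claisen path ends in an aromatic ring. Benzyl, MOM and aryl ethers are inert to Mg(OMe)2 in methanol.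

Step 9
Reactants: 12 2-[3,5-bis(benzyloxy)-2-(methoxymethoxy)phenoxy]-5-methoxybenzene-1,3-diol
Product: 13 1,3-bis(benzyloxy)-2-[3,5-bis(benzyloxy)-2-(methoxymethoxy)phenoxy]-5-methoxybenzene
Conditions: BnBr (2.5 equiv), K2CO3, DMF, 50 °C
Reagents that add atoms: benzyl bromide, BrCc1ccccc1
Why: Williamson etherification of the two phenols flanking E-1; they must be masked so that only the D-1 oxygen can act as nucleophile in step 18.

Step 10
Reactants: 13 1,3-bis(benzyloxy)-2-[3,5-bis(benzyloxy)-2-(methoxymethoxy)phenoxy]-5-methoxybenzene
Product: 14 2,4-bis(benzyloxy)-6-[2,6-bis(benzyloxy)-4-methoxyphenoxy]phenol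
Conditions: HCl (cat.), MeOH–THF, 45 °C
Reagents that add atoms: none
Why: Acid-catalysed acetal methanolysis of the MOM ether; the methoxymethyl unit is carried off by the solvent as dimethoxymethane, and benzyl, methyl and diaryl ethers are stable to catalytic acid.

Step 11
Reactants: 15 5-bromobenzene-1,3-diol
Product: 16 1,3-bis(benzyloxy)-5-bromobenzene
Conditions: BnBr (2.2 equiv), K2CO3, acetone, reflux
Reagents that add atoms: benzyl bromide, BrCc1ccccc1
Why: Williamson etherification of both phenols gives the ring A bromide.

Step 12
Reactants: 5 2-(allyloxy)-4,6-bis(benzyloxy)phenol; 16 1,3-bis(benzyloxy)-5-bromobenzene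
Product: 17 1-(allyloxy)-3,5-bis(benzyloxy)-2-[3,5-bis(benzyloxy)phenoxy]benzene
Conditions: CuI (10 mol%), picolinic acid (20 mol%), K3PO4, DMSO, 90 °C
Reagents that add atoms: none
Why: Ullmann diaryl ether synthesis: monovalent copper with picolinate as ligand couples a di-ortho-oxygenated phenol with an unhindered aryl bromide, the classical pairing for phlorethol ethers; the allyl ether is inert.

Step 13
Reactants: 17 1-(allyloxy)-3,5-bis(benzyloxy)-2-[3,5-bis(benzyloxy)phenoxy]benzene
Product: 18 3,5-bis(benzyloxy)-2-[3,5-bis(benzyloxy)phenoxy]phenol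
Conditions: Pd(PPh3)4 (cat.), morpholine, THF, rt
Reagents that add atoms: none
Why: Tsuji–Trost-type deallylation as in step 5 frees the B-6 hydroxyl; benzyl and diaryl ethers are untouched.

Step 14
Reactants: 19 5-bromo-1,3-difluoro-2-nitrobenzene
Product: 20 1,3-bis(benzyloxy)-5-bromo-2-nitrobenzene
Conditions: BnOH (2.2 equiv), NaH, THF, 0 °C to rt
Reagents that add atoms: benzyl alcohol, OCc1ccccc1
Why: Twofold SNAr: both fluorides are ortho to the nitro group and fluoride is by far the better nucleofuge in addition–elimination, so the para bromide is kept.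

Step 15
Reactants: 20 1,3-bis(benzyloxy)-5-bromo-2-nitrobenzene
Product: 21 2,6-bis(benzyloxy)-4-bromoaniline
Conditions: Fe powder, NH4Cl, EtOH–H2O, 80 °C
Reagents that add atoms: none
Why: Béchamp-type dissolving-metal reduction of the nitro group; unlike catalytic hydrogenation it leaves the aryl bromide and the benzyl ethers untouched.

Step 16
Reactants: 21 2,6-bis(benzyloxy)-4-bromoaniline
Product: 23 1,3-bis(benzyloxy)-5-bromo-2-iodobenzene, via diazonium tosylate 22 (not isolated)
Conditions: p-TsOH·H2O, NaNO2, KI, MeCN–H2O, 10 °C to rt
Reagents that add atoms: potassium iodide, [K+].[I-]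
Why: Diazotisation followed by Sandmeyer-type iododediazoniation (iodide itself reduces the diazonium ion, no copper needed); this puts the more reactive halogen on the crowded C-1 of ring C.

Step 17
Reactants: 18 3,5-bis(benzyloxy)-2-[3,5-bis(benzyloxy)phenoxy]phenol; 23 1,3-bis(benzyloxy)-5-bromo-2-iodobenzene
Product: 24 1,3-bis(benzyloxy)-2-{3,5-bis(benzyloxy)-2-[3,5-bis(benzyloxy)phenoxy]phenoxy}-5-bromobenzene
Conditions: CuI (10 mol%), picolinic acid (20 mol%), K3PO4, DMSO, 80 °C, 23 in excess (3 equiv)
Reagents that add atoms: none
Why: Ullmann coupling run to be chemoselective for the weaker C–I bond, helped by the two ortho benzyloxy groups that can coordinate copper, at a temperature where the C–Br bond reacts slowly. Excess 23 suppresses a second coupling of the product.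

Step 18
Reactants: 14 2,4-bis(benzyloxy)-6-[2,6-bis(benzyloxy)-4-methoxyphenoxy]phenol; 24 1,3-bis(benzyloxy)-2-{3,5-bis(benzyloxy)-2-[3,5-bis(benzyloxy)phenoxy]phenoxy}-5-bromobenzene
Product: 25 decabenzyl ether of 26 (the target with benzyl ethers on all hydroxyls of rings A to D and on E-2 and E-6, and a methyl ether on E-4)
Conditions: CuI (20 mol%), picolinic acid (40 mol%), K3PO4, DMSO–toluene, 105 °C
Reagents that add atoms: none
Why: Ullmann diaryl ether synthesis of the same type as step 12: a di-ortho-substituted phenoxide (D-1–O) with an aryl bromide that has no ortho substituent (C-4). All other hydroxyls are ethers, so only one C–O bond can form.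

Step 19
Reactants: 25 decabenzyl ether of 26
Product: 26 2-{2-[4-[2-(3,5-dihydroxyphenoxy)-3,5-dihydroxyphenoxy]-3,5-dihydroxyphenoxy]-3,5-dihydroxyphenoxy}-5-methoxybenzene-1,3-diol
Conditions: H2 (1 atm), Pd/C, THF–MeOH, rt
Reagents that add atoms: none
Why: Hydrogenolysis of the ten benzyl ethers over palladium; diaryl ether and methyl ether bonds are not cleaved under these neutral conditions.

Step 20
Reactants: 26 E-4 methyl ether of the target
Product: 27 2-{2-[4-[2-(3,5-dihydroxyphenoxy)-3,5-dihydroxyphenoxy]-3,5-dihydroxyphenoxy]-3,5-dihydroxyphenoxy}benzene-1,3,5-triol (target)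
Conditions: BBr3 (excess), CH2Cl2, −78 °C to rt; then MeOH, H2O, 0 °C
Reagents that add atoms: none
Why: Lewis-acid demethylation: BBr3 turns the phenols into aryl borates, coordinates the methoxy oxygen, and bromide removes the methyl group by SN2. Diaryl ether bonds are inert to BBr3 and hydrolytic work-up should free the target.

## Compound list

1 | 2,4,6-trihydroxybenzaldehyde | O=Cc1c(O)cc(O)cc1O | starting material
2 | 2,4-bis(benzyloxy)-6-hydroxybenzaldehyde | O=Cc1c(O)cc(OCc2ccccc2)cc1OCc1ccccc1 | intermediate
3 | 2-(allyloxy)-4,6-bis(benzyloxy)benzaldehyde | C=CCOc1cc(OCc2ccccc2)cc(OCc2ccccc2)c1C=O | intermediate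
4 | 2-(allyloxy)-4,6-bis(benzyloxy)phenyl formate | C=CCOc1cc(OCc2ccccc2)cc(OCc2ccccc2)c1OC=O | intermediate
5 | 2-(allyloxy)-4,6-bis(benzyloxy)phenol | C=CCOc1cc(OCc2ccccc2)cc(OCc2ccccc2)c1O | intermediate
6 | 1-(allyloxy)-3,5-bis(benzyloxy)-2-(methoxymethoxy)benzene | C=CCOc1cc(OCc2ccccc2)cc(OCc2ccccc2)c1OCOC | intermediate
7 | 3,5-bis(benzyloxy)-2-(methoxymethoxy)phenol | COCOc1c(O)cc(OCc2ccccc2)cc1OCc1ccccc1 | intermediate
8 | 4-methoxy-6-methyl-2H-pyran-2-one | COC1=CC(=O)OC(C)=C1 | starting material
9 | 6-(bromomethyl)-4-methoxy-2H-pyran-2-one | COC1=CC(=O)OC(CBr)=C1 | intermediate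
10 | 6-{[3,5-bis(benzyloxy)-2-(methoxymethoxy)phenoxy]methyl}-4-methoxy-2H-pyran-2-one | COC1=CC(=O)OC(COc2cc(OCc3ccccc3)cc(OCc3ccccc3)c2OCOC)=C1 | intermediate
11 | methyl (2E)-6-[3,5-bis(benzyloxy)-2-(methoxymethoxy)phenoxy]-3-methoxy-5-oxohex-2-enoate | COC(=O)/C=C(/OC)CC(=O)COc1cc(OCc2ccccc2)cc(OCc2ccccc2)c1OCOC | intermediate
12 | 2-[3,5-bis(benzyloxy)-2-(methoxymethoxy)phenoxy]-5-methoxybenzene-1,3-diol | COc1cc(O)c(Oc2cc(OCc3ccccc3)cc(OCc3ccccc3)c2OCOC)c(O)c1 | intermediate
13 | 1,3-bis(benzyloxy)-2-[3,5-bis(benzyloxy)-2-(methoxymethoxy)phenoxy]-5-methoxybenzene | COc1cc(OCc2ccccc2)c(Oc2cc(OCc3ccccc3)cc(OCc3ccccc3)c2OCOC)c(OCc2ccccc2)c1 | intermediate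
14 | 2,4-bis(benzyloxy)-6-[2,6-bis(benzyloxy)-4-methoxyphenoxy]phenol | COc1cc(OCc2ccccc2)c(Oc2cc(OCc3ccccc3)cc(OCc3ccccc3)c2O)c(OCc2ccccc2)c1 | intermediate
15 | 5-bromobenzene-1,3-diol | Oc1cc(O)cc(Br)c1 | starting material
16 | 1,3-bis(benzyloxy)-5-bromobenzene | Brc1cc(OCc2ccccc2)cc(OCc2ccccc2)c1 | intermediate
17 | 1-(allyloxy)-3,5-bis(benzyloxy)-2-[3,5-bis(benzyloxy)phenoxy]benzene | C=CCOc1cc(OCc2ccccc2)cc(OCc2ccccc2)c1Oc1cc(OCc2ccccc2)cc(OCc2ccccc2)c1 | intermediate
18 | 3,5-bis(benzyloxy)-2-[3,5-bis(benzyloxy)phenoxy]phenol | Oc1cc(OCc2ccccc2)cc(OCc2ccccc2)c1Oc1cc(OCc2ccccc2)cc(OCc2ccccc2)c1 | intermediate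
19 | 5-bromo-1,3-difluoro-2-nitrobenzene | O=[N+]([O-])c1c(F)cc(Br)cc1F | starting material
20 | 1,3-bis(benzyloxy)-5-bromo-2-nitrobenzene | O=[N+]([O-])c1c(OCc2ccccc2)cc(Br)cc1OCc1ccccc1 | intermediate
21 | 2,6-bis(benzyloxy)-4-bromoaniline | Nc1c(OCc2ccccc2)cc(Br)cc1OCc1ccccc1 | intermediate
22 | 2,6-bis(benzyloxy)-4-bromobenzenediazonium 4-toluenesulfonate | N#[N+]c1c(OCc2ccccc2)cc(Br)cc1OCc1ccccc1.Cc1ccc(cc1)S([O-])(=O)=O | intermediate
23 | 1,3-bis(benzyloxy)-5-bromo-2-iodobenzene | Ic1c(OCc2ccccc2)cc(Br)cc1OCc1ccccc1 | intermediate
24 | 1,3-bis(benzyloxy)-2-{3,5-bis(benzyloxy)-2-[3,5-bis(benzyloxy)phenoxy]phenoxy}-5-bromobenzene | Brc1cc(OCc2ccccc2)c(Oc2cc(OCc3ccccc3)cc(OCc3ccccc3)c2Oc2cc(OCc3ccccc3)cc(OCc3ccccc3)c2)c(OCc2ccccc2)c1 | intermediate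
25 | decabenzyl ether of 26 (benzyl on all hydroxyls of rings A to D and on E-2, E-6; methyl on E-4) | C(c1ccccc1)Oc1cc(OCc2ccccc2)cc(Oc2c(OCc3ccccc3)cc(OCc3ccccc3)cc2Oc2c(OCc3ccccc3)cc(Oc3c(OCc4ccccc4)cc(OCc4ccccc4)cc3Oc3c(OCc4ccccc4)cc(OC)cc3OCc3ccccc3)cc2OCc2ccccc2)c1 | intermediate
26 | 2-{2-[4-[2-(3,5-dihydroxyphenoxy)-3,5-dihydroxyphenoxy]-3,5-dihydroxyphenoxy]-3,5-dihydroxyphenoxy}-5-methoxybenzene-1,3-diol | Oc1cc(O)cc(Oc2c(O)cc(O)cc2Oc2c(O)cc(Oc3c(O)cc(O)cc3Oc3c(O)cc(OC)cc3O)cc2O)c1 | intermediate
27 | 2-{2-[4-[2-(3,5-dihydroxyphenoxy)-3,5-dihydroxyphenoxy]-3,5-dihydroxyphenoxy]-3,5-dihydroxyphenoxy}benzene-1,3,5-triol (CNP0018313.0) | Oc1cc(O)cc(Oc2c(O)cc(O)cc2Oc2c(O)cc(Oc3c(O)cc(O)cc3Oc3c(O)cc(O)cc3O)cc2O)c1 | target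

## Step count and risks

Total step count: 20. Longest linear sequence: 12 steps (steps 1–5, 7–10 and 18–20, from 1 to 27).

Least certain steps:

Step 8 (key step, proposed new method). The most likely failure is that C-acylation does not take place. Chain carbon 6 is acidified by one carbonyl only, whereas the methylene at chain carbon 4 is deprotonated first, so the material may merely shuttle between pyrone and open enoate, or be lost by ester hydrolysis if water is present. The fallback uses known chemistry and brings ring E in preformed.
- It sets out from 7. 1,3,5-Tris(benzyloxy)benzene F1 (purchased) is mono-iodinated with N-iodosuccinimide in MeCN to 1,3,5-tris(benzyloxy)-2-iodobenzene F2; the three ring positions are equivalent.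
- Ullmann coupling of 7 with F2 (CuI, picolinic acid, K3PO4, DMSO, 90 °C) should give 1,3,5-tris(benzyloxy)-2-[3,5-bis(benzyloxy)-2-(methoxymethoxy)phenoxy]benzene F3.
- MOM removal as in step 10 gives 2,4-bis(benzyloxy)-6-[2,4,6-tris(benzyloxy)phenoxy]phenol F4, and coupling with 24 as in step 18 gives the undecabenzyl ether of the target F5.
- Hydrogenolysis (H2, Pd/C) comes back to the route at 27; step 20 is then not needed.

Step 17. The most likely failure is loss of chemoselectivity: the iodide is shielded by two ortho substituents while the bromide is unhindered, so coupling at C–Br or a second coupling of the product may compete. The fallback replaces copper catalysis by a metal-free aryl transfer from trivalent iodine.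
- It sets out from 23, which is oxidised with mCPBA and p-TsOH·H2O in MeCN and captured by 1,3,5-trimethoxybenzene to give [2,6-bis(benzyloxy)-4-bromophenyl](2,4,6-trimethoxyphenyl)iodonium 4-toluenesulfonate F6.
- The potassium phenoxide of 18 (K2CO3, toluene–MeCN, 50 °C) should take up the less electron-rich, bromine-bearing aryl group of F6 and leave the C–Br bond untouched. It comes back at 24.

Step 18. The most likely failure is slow coupling, because the D-1 phenoxide is shielded by two ortho ether groups and both partners are large; protodehalogenation of 24 and oxidative degradation of 14 could then compete. The fallback reverses the order of the two copper couplings, so that the most hindered phenol meets a small halide used in excess.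
- It sets out from 14, with 21 and 18 taken from the route. Compound 21 is converted by Sandmeyer bromination (t-BuONO, CuBr2, MeCN) into 1,3-bis(benzyloxy)-2,5-dibromobenzene F7.
- Compound 14 is coupled with excess F7 at its unhindered bromide (CuI, picolinic acid, K3PO4, DMSO, 90 °C) to give the ring C–D–E bromide F8.
- F8 is coupled with 18 (CuI, 2,2,6,6-tetramethylheptane-3,5-dione, Cs2CO3, NMP, 120 °C). It comes back at 25.

Step 20. The most likely failure is incomplete demethylation, or oxidation and acid-induced ether exchange of the unprotected, poorly soluble polyphenol during the Lewis-acid treatment. The fallback avoids exposing a free polyphenol: it sets out from 25 and cleaves benzyl and methyl ethers in one flask with BBr3 and pentamethylbenzene as cation trap (CH2Cl2, −78 to 0 °C). The phenols stay bound as borates until hydrolytic work-up, and it comes back at 27 without passing through 26.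

Step 1. The most likely failure is over- and under-alkylation, with some C-benzylation of the phloroglucinol nucleus, since the three hydroxyls differ only by chelation. The fallback sets out from 1: exhaustive benzylation (BnBr, K2CO3, DMF, 60 °C) gives 2,4,6-tris(benzyloxy)benzaldehyde F9. MgBr2·OEt2 in toluene–Et2O then removes one benzyl group ortho to the formyl group by chelation-directed cleavage, and it comes back at 2.

## Further compounds

F1 | step 8 | 1,3,5-tris(benzyloxy)benzene (purchased) | c1ccc(COc2cc(OCc3ccccc3)cc(OCc3ccccc3)c2)cc1
F2 | step 8 | 1,3,5-tris(benzyloxy)-2-iodobenzene | Ic1c(OCc2ccccc2)cc(OCc2ccccc2)cc1OCc1ccccc1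
F3 | step 8 | 1,3,5-tris(benzyloxy)-2-[3,5-bis(benzyloxy)-2-(methoxymethoxy)phenoxy]benzene | COCOc1c(OCc2ccccc2)cc(OCc2ccccc2)cc1Oc1c(OCc2ccccc2)cc(OCc2ccccc2)cc1OCc1ccccc1
F4 | step 8 | 2,4-bis(benzyloxy)-6-[2,4,6-tris(benzyloxy)phenoxy]phenol | Oc1c(OCc2ccccc2)cc(OCc2ccccc2)cc1Oc1c(OCc2ccccc2)cc(OCc2ccccc2)cc1OCc1ccccc1
F5 | step 8 | undecabenzyl ether of the target | C(c1ccccc1)Oc1cc(OCc2ccccc2)cc(Oc2c(OCc3ccccc3)cc(OCc3ccccc3)cc2Oc2c(OCc3ccccc3)cc(Oc3c(OCc4ccccc4)cc(OCc4ccccc4)cc3Oc3c(OCc4ccccc4)cc(OCc4ccccc4)cc3OCc3ccccc3)cc2OCc2ccccc2)c1
F6 | step 17 | [2,6-bis(benzyloxy)-4-bromophenyl](2,4,6-trimethoxyphenyl)iodonium 4-toluenesulfonate | COc1cc(OC)c([I+]c2c(OCc3ccccc3)cc(Br)cc2OCc2ccccc2)c(OC)c1.Cc1ccc(cc1)S([O-])(=O)=O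
F7 | step 18 | 1,3-bis(benzyloxy)-2,5-dibromobenzene | Brc1cc(OCc2ccccc2)c(Br)c(OCc2ccccc2)c1
F8 | step 18 | 1,3-bis(benzyloxy)-5-{2,4-bis(benzyloxy)-6-[2,6-bis(benzyloxy)-4-methoxyphenoxy]phenoxy}-2-bromobenzene | Brc1c(OCc2ccccc2)cc(Oc2c(OCc3ccccc3)cc(OCc3ccccc3)cc2Oc2c(OCc3ccccc3)cc(OC)cc2OCc2ccccc2)cc1OCc1ccccc1
F0 | step 20 | none | none
F9 | step 1 | 2,4,6-tris(benzyloxy)benzaldehyde | O=Cc1c(OCc2ccccc2)cc(OCc2ccccc2)cc1OCc1ccccc1
A1 | alternative 1 | diethyl 5-[3,5-bis(benzyloxy)phenoxy]-2,4,6-trihydroxybenzene-1,3-dicarboxylate | CCOC(=O)c1c(O)c(C(=O)OCC)c(O)c(Oc2cc(OCc3ccccc3)cc(OCc3ccccc3)c2)c1O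
A2 | alternative 1 | diethyl 2-[3,5-bis(benzyloxy)phenoxy]propanedioate | CCOC(=O)C(Oc1cc(OCc2ccccc2)cc(OCc2ccccc2)c1)C(=O)OCC
A3 | alternative 1 | diethyl 3-oxopentanedioate | CCOC(=O)CC(=O)CC(=O)OCC
A4 | alternative 2 | heptamethyl ether of the target with free hydroxyls at A-5, B-4, D-4 and E-4 | COc1cc(O)cc(Oc2c(OC)cc(O)cc2Oc2c(OC)cc(Oc3c(OC)cc(O)cc3Oc3c(OC)cc(O)cc3OC)cc2OC)c1
A5 | alternative 2 | tetradeoxy heptamethyl pentamer (A4 with H in place of the four hydroxyls) | COc1cccc(Oc2c(OC)cccc2Oc2c(OC)cc(Oc3c(OC)cccc3Oc3c(OC)cccc3OC)cc2OC)c1
A6 | alternative 3 | 3-[2,4-bis(benzyloxy)-6-(methoxymethoxy)phenoxy]-5-ethoxyphenol | CCOc1cc(O)cc(Oc2c(OCc3ccccc3)cc(OCc3ccccc3)cc2OCOC)c1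
A7 | alternative 3 | 3-ethoxycyclobut-2-en-1-one | CCOC1=CC(=O)C1
A8 | alternative 3 | 1,5-bis(benzyloxy)-2-(ethynyloxy)-3-(methoxymethoxy)benzene | C#COc1c(OCc2ccccc2)cc(OCc2ccccc2)cc1OCOC
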